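**Strategy.** Ring C is cut at O1–C2 and C3–C4, so that ring A with C4 becomes a salicylaldehyde, and C2, C3 and ring B become a cinnamaldehyde whose carbonyl carbon stays on C3 as a formyl group standing in for the C3 oxygen. One aminocatalytic oxa-Michael/aldol condensation forms both bonds, closes ring C and sets C2 (R). The precursors are 4-(benzyloxy)-2-hydroxy-6-(methoxymethoxy)benzaldehyde, in which MOM marks the later O5 gallate site and benzyl the later free O7, and (E)-3,4,5-tris(benzyloxy)cinnamaldehyde. The formyl group is then degraded to the C3 ketone, reduced cis, and both gallates are installed before global hydrogenolysis.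

Key step: step 4

Remark on the catalyst: the sense of induction is assigned from the usual shielding model for the E-configured iminium ion of an (S)-diarylprolinol silyl ether (attack on the Si face of the β-carbon of a β-aryl enal). Should analysis of 7 show the opposite sense, the (R)-catalyst would be used with no other change.

Remark on descriptors: the arrangement in space at C2 is the same from 6 to 16. It is labelled 2S in 6 (and in F4) only because C3 ranks below ring B there.

**Step 1**
Reactants: 1 2,4,6-trihydroxybenzaldehyde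
Product: 2 4-(benzyloxy)-2,6-dihydroxybenzaldehyde
Conditions: BnBr (1.0 equiv), NaHCO3, DMF, 40 °C
Reagents that add atoms: benzyl bromide, BrCc1ccccc1
Why: Williamson etherification in which bicarbonate ionises only the 4-OH (para to the formyl group, not held in a hydrogen bond and therefore the most acidic), while the two chelated ortho hydroxyls stay unreactive.

**Step 2**
Reactants: 2 4-(benzyloxy)-2,6-dihydroxybenzaldehyde
Product: 3 4-(benzyloxy)-2-hydroxy-6-(methoxymethoxy)benzaldehyde
Conditions: MOMCl (1.1 equiv), i-Pr2NEt, CH2Cl2, 0 °C to rt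
Reagents that add atoms: chloromethyl methyl ether, COCCl
Why: O-alkylation with an α-chloro ether (acetal-type ether formation) of one of two equivalent hydroxyls, after which the remaining one is locked in the hydrogen bond to the formyl oxygen and should resist a second alkylation under amine-base conditions.

**Step 3**
Reactants: 4 3,4,5-tris(benzyloxy)benzaldehyde
Product: 5 (E)-3-[3,4,5-tris(benzyloxy)phenyl]prop-2-enal
Conditions: Ph3P=CHCHO (1.2 equiv), toluene, 80 °C
Reagents that add atoms: (triphenylphosphoranylidene)acetaldehyde, O=CC=P(c1ccccc1)(c1ccccc1)c1ccccc1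
Why: Wittig olefination with a stabilised ylide, which should give the E-enal, the small excess of ylide keeping a second homologation low.

**Step 4**
Reactants: 3 4-(benzyloxy)-2-hydroxy-6-(methoxymethoxy)benzaldehyde; 5 (E)-3-[3,4,5-tris(benzyloxy)phenyl]prop-2-enal (1.3 equiv)
Product: 7 (2R)-7-(benzyloxy)-5-(methoxymethoxy)-2-[3,4,5-tris(benzyloxy)phenyl]-2H-chromene-3-carbaldehyde, via aldol adduct 6 (not isolated)
Conditions: (S)-2-[diphenyl(trimethylsilyloxy)methyl]pyrrolidine (20 mol %), 2-nitrobenzoic acid (20 mol %), 4 Å MS, toluene, rt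
Reagents that add atoms: none
Why: The secondary amine condenses with enal 5 to an E-configured iminium ion, the phenol oxygen of 3 adds to its β-carbon (O1–C2), and the resulting enamine attacks the neighbouring formyl carbon (C3–C4) to give aldol 6, which loses water to the conjugated aldehyde 7 and releases the catalyst. The closest known reaction type is the diarylprolinol-silyl-ether-catalysed domino oxa-Michael/aldol condensation of salicylaldehydes with β-aryl enals. Ring C closes in the aldol event, a 6-exo-trig attack of the enamine carbon on the aryl aldehyde carbonyl. The only lasting stereocentre, C2, is set by the catalyst: the diphenyl(trimethylsilyloxy)methyl group of the (S)-pyrrolidine covers the Re face of the β-carbon, so the phenol should enter on the Si face, which corresponds to 2R, while the C3 and C4 centres of 6 vanish on dehydration. The step needs enantiofacial control, O- instead of C-alkylation of the phloroglucinol-type ring, and iminium formation at the enal and not at the aryl aldehyde. The formyl group deactivates the ring carbons and its hindered, hydrogen-bonded carbonyl does not compete for the amine, only the O-adduct can cyclise, and the final dehydration draws the reversible oxa-Michael equilibrium forward.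

**Step 5**
Reactants: 7 (2R)-7-(benzyloxy)-5-(methoxymethoxy)-2-[3,4,5-tris(benzyloxy)phenyl]-2H-chromene-3-carbaldehyde
Product: 8 (2R)-7-(benzyloxy)-5-(methoxymethoxy)-2-[3,4,5-tris(benzyloxy)phenyl]-2H-chromene-3-carboxylic acid
Conditions: NaClO2, NaH2PO4, 2-methylbut-2-ene (excess), t-BuOH/THF/H2O, 0 °C to rt
Reagents that add atoms: sodium chlorite, [Na+].[O-]Cl=O
Why: Pinnick oxidation, which converts enals to enoic acids without touching the double bond or C2, the alkene scavenger removing hypochlorous acid before it can chlorinate the electron-rich rings and the buffered medium sparing the MOM ether.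

**Step 6**
Reactants: 8 (2R)-7-(benzyloxy)-5-(methoxymethoxy)-2-[3,4,5-tris(benzyloxy)phenyl]-2H-chromene-3-carboxylic acid
Product: 11 (2R)-7-(benzyloxy)-5-(methoxymethoxy)-2-[3,4,5-tris(benzyloxy)phenyl]-2H-chromen-3(4H)-one, via acyl azide 9 (not isolated), via vinyl isocyanate 10 (not isolated)
Conditions: (PhO)2P(O)N3, Et3N, toluene, 0 °C to rt, then 85 °C; then 1 M aq HCl, THF, rt
Reagents that add atoms: water, O (ketone oxygen of 11); diphenylphosphoryl azide, [N-]=[N+]=NP(=O)(Oc1ccccc1)Oc1ccccc1 (nitrogen of 9 and 10 only)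
Why: Curtius rearrangement of the enoyl azide to the vinyl isocyanate, whose mild acid hydrolysis passes through the carbamic acid and the C3 enamine to the ketone (the established route from 2H-chromene-3-carboxylic acids to chroman-3-ones), with short contact to dilute acid at rt meant to spare the MOM ether and the C2 centre.

**Step 7**
Reactants: 11 (2R)-7-(benzyloxy)-5-(methoxymethoxy)-2-[3,4,5-tris(benzyloxy)phenyl]-2H-chromen-3(4H)-one
Product: 12 (2R,3R)-7-(benzyloxy)-5-(methoxymethoxy)-2-[3,4,5-tris(benzyloxy)phenyl]-3,4-dihydro-2H-chromen-3-ol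
Conditions: LiBH(s-Bu)3, THF, −78 °C; then H2O
Reagents that add atoms: none
Why: Substrate-controlled ketone reduction with a bulky trialkylborohydride, which should attack equatorially on the face away from the pseudo-equatorial C2 aryl group and so give the axial 3-OH cis to ring B (3R), as is established for benzylated flavan-3-ones.

**Step 8**
Reactants: 12 (2R,3R)-7-(benzyloxy)-5-(methoxymethoxy)-2-[3,4,5-tris(benzyloxy)phenyl]-3,4-dihydro-2H-chromen-3-ol
Product: 13 (2R,3R)-7-(benzyloxy)-2-[3,4,5-tris(benzyloxy)phenyl]-3,4-dihydro-2H-chromene-3,5-diol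
Conditions: HCl (1.25 M in MeOH), THF, rt
Reagents that add atoms: none
Why: Acid-catalysed transacetalisation of the aryl MOM ether to methanol, under which benzyl ethers, the secondary alcohol and both stereocentres should be unaffected.

**Step 9**
Reactants: 13 (2R,3R)-7-(benzyloxy)-2-[3,4,5-tris(benzyloxy)phenyl]-3,4-dihydro-2H-chromene-3,5-diol; 14 3,4,5-tris(benzyloxy)benzoic acid (3 equiv)
Product: 15 (2R,3R)-7-(benzyloxy)-2-[3,4,5-tris(benzyloxy)phenyl]-3,4-dihydro-2H-chromene-3,5-diyl bis[3,4,5-tris(benzyloxy)benzoate]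
Conditions: DCC (3 equiv), DMAP (0.5 equiv), CH2Cl2, 0 °C to rt
Reagents that add atoms: none
Why: Steglich esterification, in which the acylpyridinium intermediate acylates both the C5 phenol and the axial C3 alcohol with retention at C3, since no C–O bond of the flavan is broken.

**Step 10**
Reactants: 15 (2R,3R)-7-(benzyloxy)-2-[3,4,5-tris(benzyloxy)phenyl]-3,4-dihydro-2H-chromene-3,5-diyl bis[3,4,5-tris(benzyloxy)benzoate]
Product: 16 (2R,3R)-7-hydroxy-2-(3,4,5-trihydroxyphenyl)-3,4-dihydro-2H-chromene-3,5-diyl bis(3,4,5-trihydroxybenzoate) (epigallocatechin 3,5-digallate)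
Conditions: H2 (1 atm), Pd(OH)2 on carbon, THF/MeOH, rt; filtration under argon
Reagents that add atoms: none
Why: Catalytic hydrogenolysis of all ten benzyl ethers under neutral conditions, which is established for benzylated catechin gallates and should leave both esters, the ring C ether and the two stereocentres intact.

**Compound list**

1 | 2,4,6-trihydroxybenzaldehyde | O=Cc1c(O)cc(O)cc1O | starting material
2 | 4-(benzyloxy)-2,6-dihydroxybenzaldehyde | O=Cc1c(O)cc(OCc2ccccc2)cc1O | intermediate
3 | 4-(benzyloxy)-2-hydroxy-6-(methoxymethoxy)benzaldehyde | O=Cc1c(O)cc(OCc2ccccc2)cc1OCOC | intermediate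
4 | 3,4,5-tris(benzyloxy)benzaldehyde | O=Cc1cc(OCc2ccccc2)c(OCc2ccccc2)c(OCc2ccccc2)c1 | starting material
5 | (E)-3-[3,4,5-tris(benzyloxy)phenyl]prop-2-enal | O=C/C=C/c1cc(OCc2ccccc2)c(OCc2ccccc2)c(OCc2ccccc2)c1 | intermediate
6 | (2S)-7-(benzyloxy)-4-hydroxy-5-(methoxymethoxy)-2-[3,4,5-tris(benzyloxy)phenyl]-3,4-dihydro-2H-chromene-3-carbaldehyde (aldol adduct, carried on the catalyst; C3 and C4 not controlled and lost on dehydration) | O=CC1C(O)c2c(OCOC)cc(OCc3ccccc3)cc2O[C@@H]1c1cc(OCc2ccccc2)c(OCc2ccccc2)c(OCc2ccccc2)c1 | intermediate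
7 | (2R)-7-(benzyloxy)-5-(methoxymethoxy)-2-[3,4,5-tris(benzyloxy)phenyl]-2H-chromene-3-carbaldehyde | O=CC1=Cc2c(OCOC)cc(OCc3ccccc3)cc2O[C@@H]1c1cc(OCc2ccccc2)c(OCc2ccccc2)c(OCc2ccccc2)c1 | intermediate
8 | (2R)-7-(benzyloxy)-5-(methoxymethoxy)-2-[3,4,5-tris(benzyloxy)phenyl]-2H-chromene-3-carboxylic acid | O=C(O)C1=Cc2c(OCOC)cc(OCc3ccccc3)cc2O[C@@H]1c1cc(OCc2ccccc2)c(OCc2ccccc2)c(OCc2ccccc2)c1 | intermediate
9 | (2R)-7-(benzyloxy)-5-(methoxymethoxy)-2-[3,4,5-tris(benzyloxy)phenyl]-2H-chromene-3-carbonyl azide | [N-]=[N+]=NC(=O)C1=Cc2c(OCOC)cc(OCc3ccccc3)cc2O[C@@H]1c1cc(OCc2ccccc2)c(OCc2ccccc2)c(OCc2ccccc2)c1 | intermediate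
10 | (2R)-7-(benzyloxy)-3-isocyanato-5-(methoxymethoxy)-2-[3,4,5-tris(benzyloxy)phenyl]-2H-chromene | O=C=NC1=Cc2c(OCOC)cc(OCc3ccccc3)cc2O[C@@H]1c1cc(OCc2ccccc2)c(OCc2ccccc2)c(OCc2ccccc2)c1 | intermediate
11 | (2R)-7-(benzyloxy)-5-(methoxymethoxy)-2-[3,4,5-tris(benzyloxy)phenyl]-2H-chromen-3(4H)-one | O=C1Cc2c(OCOC)cc(OCc3ccccc3)cc2O[C@@H]1c1cc(OCc2ccccc2)c(OCc2ccccc2)c(OCc2ccccc2)c1 | intermediate
12 | (2R,3R)-7-(benzyloxy)-5-(methoxymethoxy)-2-[3,4,5-tris(benzyloxy)phenyl]-3,4-dihydro-2H-chromen-3-ol (2,3-cis) | COCOc1cc(OCc2ccccc2)cc2c1C[C@@H](O)[C@@H](c1cc(OCc3ccccc3)c(OCc3ccccc3)c(OCc3ccccc3)c1)O2 | intermediate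
13 | (2R,3R)-7-(benzyloxy)-2-[3,4,5-tris(benzyloxy)phenyl]-3,4-dihydro-2H-chromene-3,5-diol | Oc1cc(OCc2ccccc2)cc2c1C[C@@H](O)[C@@H](c1cc(OCc3ccccc3)c(OCc3ccccc3)c(OCc3ccccc3)c1)O2 | intermediate
14 | 3,4,5-tris(benzyloxy)benzoic acid | O=C(O)c1cc(OCc2ccccc2)c(OCc2ccccc2)c(OCc2ccccc2)c1 | starting material
15 | (2R,3R)-7-(benzyloxy)-2-[3,4,5-tris(benzyloxy)phenyl]-3,4-dihydro-2H-chromene-3,5-diyl bis[3,4,5-tris(benzyloxy)benzoate] | O=C(Oc1cc(OCc2ccccc2)cc2c1C[C@@H](OC(=O)c1cc(OCc3ccccc3)c(OCc3ccccc3)c(OCc3ccccc3)c1)[C@@H](c1cc(OCc3ccccc3)c(OCc3ccccc3)c(OCc3ccccc3)c1)O2)c1cc(OCc2ccccc2)c(OCc2ccccc2)c(OCc2ccccc2)c1 | intermediate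
16 | (2R,3R)-7-hydroxy-2-(3,4,5-trihydroxyphenyl)-3,4-dihydro-2H-chromene-3,5-diyl bis(3,4,5-trihydroxybenzoate), epigallocatechin 3,5-digallate | O=C(Oc1cc(O)cc2c1C[C@@H](OC(=O)c1cc(O)c(O)c(O)c1)[C@@H](c1cc(O)c(O)c(O)c1)O2)c1cc(O)c(O)c(O)c1 | target

**Step count.** Total: 10 steps. Longest linear sequence: 9 steps (from 1 through steps 1, 2 and 4 to 10). The enal branch adds step 3, and 14 is used as purchased.

**Steps most likely to fail**

Step 4. The aldol closure onto the doubly ortho-substituted, hydrogen-bonded and electron-rich formyl group may be slow. The reversible oxa-Michael adduct would then fall back to 3 and 5 and the bulky catalyst would turn over poorly, and warming to force conversion would erode facial selectivity. The fallback replaces asymmetric catalysis by a racemic annulation and classical resolution. Setting out from 3 and 5, the same two bonds are closed with a small achiral amine (pyrrolidine 30 mol %, PhCO2H, DMSO, 40 °C), which should give racemic 7-(benzyloxy)-5-(methoxymethoxy)-2-[3,4,5-tris(benzyloxy)phenyl]-2H-chromene-3-carbaldehyde F1. Chlorite oxidation as in step 5 should give racemic 7-(benzyloxy)-5-(methoxymethoxy)-2-[3,4,5-tris(benzyloxy)phenyl]-2H-chromene-3-carboxylic acid F2. Crystallisation with 1-phenylethylamine (used as whichever enantiomer precipitates the 2R acid) from EtOAc/EtOH is expected to deliver the less soluble diastereomeric salt, 1-phenylethanaminium (2R)-7-(benzyloxy)-5-(methoxymethoxy)-2-[3,4,5-tris(benzyloxy)phenyl]-2H-chromene-3-carboxylate F3. Cold dilute HCl releases the acid and the route is rejoined at 8, at the cost of half the material.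

Step 6. During acid hydrolysis the C3 iminium/enamine or the ketone may tautomerise towards C2 and so lose configurational purity. The liberated enamine may also capture unreacted isocyanate as a urea, and the MOM ether may be cleaved prematurely. The fallback removes the formyl carbon as CO and oxygenates C3 by hydroboration. Setting out from 7, RhCl(PPh3)3 (1.1 equiv, toluene, 110 °C) should decarbonylate the enal to (2S)-7-(benzyloxy)-5-(methoxymethoxy)-2-[3,4,5-tris(benzyloxy)phenyl]-2H-chromene F4. BH3·THF followed by NaOH/H2O2 should place boron and then oxygen on C3, the carbon remote from ring A, anti to ring B, giving (2R,3S)-7-(benzyloxy)-5-(methoxymethoxy)-2-[3,4,5-tris(benzyloxy)phenyl]-3,4-dihydro-2H-chromen-3-ol F5, whose C3 configuration does not matter. Oxidation with the triacetoxyperiodinane DMP (NaHCO3, CH2Cl2) under neutral conditions returns to the route at 11.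

Step 1. A second benzylation at an ortho hydroxyl and C-benzylation of the phloroglucinol-type phenoxide may compete with the wanted mono-O-alkylation. The fallback replaces phenoxide alkylation by a redox-condensation etherification. Setting out from 1, a Mitsunobu reaction with BnOH, PPh3 and diisopropyl azodicarboxylate (THF, 0 °C) should engage only the most acidic, non-chelated 4-OH and generates no ambident phenoxide. It arrives directly at 2 and makes no compound outside the list (line F0).

**Further compounds**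

F1 | step 4 | racemic 7-(benzyloxy)-5-(methoxymethoxy)-2-[3,4,5-tris(benzyloxy)phenyl]-2H-chromene-3-carbaldehyde | O=CC1=Cc2c(OCOC)cc(OCc3ccccc3)cc2OC1c1cc(OCc2ccccc2)c(OCc2ccccc2)c(OCc2ccccc2)c1
F2 | step 4 | racemic 7-(benzyloxy)-5-(methoxymethoxy)-2-[3,4,5-tris(benzyloxy)phenyl]-2H-chromene-3-carboxylic acid | O=C(O)C1=Cc2c(OCOC)cc(OCc3ccccc3)cc2OC1c1cc(OCc2ccccc2)c(OCc2ccccc2)c(OCc2ccccc2)c1
F3 | step 4 | 1-phenylethanaminium (2R)-7-(benzyloxy)-5-(methoxymethoxy)-2-[3,4,5-tris(benzyloxy)phenyl]-2H-chromene-3-carboxylate (amine stereochemistry not shown) | [O-]C(=O)C1=Cc2c(OCOC)cc(OCc3ccccc3)cc2O[C@@H]1c1cc(OCc2ccccc2)c(OCc2ccccc2)c(OCc2ccccc2)c1.CC([NH3+])c1ccccc1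
F4 | step 6 | (2S)-7-(benzyloxy)-5-(methoxymethoxy)-2-[3,4,5-tris(benzyloxy)phenyl]-2H-chromene | C1=Cc2c(OCOC)cc(OCc3ccccc3)cc2O[C@@H]1c1cc(OCc2ccccc2)c(OCc2ccccc2)c(OCc2ccccc2)c1
F5 | step 6 | (2R,3S)-7-(benzyloxy)-5-(methoxymethoxy)-2-[3,4,5-tris(benzyloxy)phenyl]-3,4-dihydro-2H-chromen-3-ol | COCOc1cc(OCc2ccccc2)cc2c1C[C@H](O)[C@@H](c1cc(OCc3ccccc3)c(OCc3ccccc3)c(OCc3ccccc3)c1)O2
F0 | step 1 | none | none
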